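Its constants are invented; the flask was simulated.

The constants of the two steps that consume G lie close, 2.5 /M/min for G + X and 2.3 /M/min for G + D, so I looked to the concentrations to part them.

    G + D → G.D (k1 = 2.3 /M/min, Ea1 = 66.0 kJ/mol)
    X + D → X.D (k2 = 2.4 /M/min, Ea2 = 68.0 kJ/mol)
    G + X → G.X (k3 = 2.5 /M/min, Ea3 = 67.0 kJ/mol)
    D + G.D ⇌ D.G.D, settled at all times (K4 = 87 /M, ΔH4 = −22.0 kJ/mol)
    Z ⇌ D, rate k5*(cs5 - [D]) while solid is left; crystals form when [D] > cs5 (cs5 = 14 mM, k5 = 0.11 /min)
    (constants at 25 °C)

common to all: Z 66.0 mM; time 25 min

| run | G | X | remark | temperature |
|---|---|---|---|---|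
| midnight | 33 mM | 66.0 mM (fed, over 15 min) | the addition at −15 °C, then warmed to 25 °C; the feed brings no volume worth counting |  |
| dawn | 33 mM | 66.0 mM | everything together at the start at −15 °C, warmed to 25 °C at 15 min |  |
| spring | 33 mM (fed, over 15 min) | 66.0 mM | all else is in the flask from the start; the feed brings no volume worth counting | 25 °C |
| winter | 33 mM | 66.0 mM | everything together at the start | 25 °C |
| noon | 33 mM | 66.0 mM (fed, over 15 min) | all else is in the flask from the start; the feed brings no volume worth counting | 25 °C |

- the flask that comes out highest in amount of G.X, in percent of the G charged, or "all alike" when all lie within 1.5 percentage points (midnight / dawn / spring / winter / noon / all alike)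
- G.X at the end, in percent of the G charged, midnight
- G.X at the end, in percent of the G charged, dawn
- G.X at the end, in percent of the G charged, spring
- G.X at the end, in percent of the G charged, winter
- G.X at the end, in percent of the G charged, noon

- G.D is meant together with its D.G.D
- solid, in amounts per volume of the solution: Z
- the list of constants is for 25 °C, to be carried to other temperatures by the activation energies and enthalpies
- at the start none of Z is in solution

G is the reagent charged in the smaller amount, and its balance has a loss to G.X and a loss to G.D, so I followed the winter flask through those two rates.

At the start of winter [G.X] climbs with the slope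

slope = 2.5 /M/min × 33 mM × 66.0 mM = 5.44 mM/min

At that [X], G halves in 4.2 min by this step alone, and I put the crossing of the falling [G] with the rising [G.X] near that time, a little later as [X] sinks.

In winter [D] starts from nothing and rises at 1.54 mM/min from the solid. X removes it, and with [X] held as charged its balance bends over at a plateau:

[D]* = 0.11 /min × 14 mM / (0.11 /min + 2.4 /M/min × 66.0 mM) = 5.74 mM

The knee comes after about 3.73 min. I left out the draw of G on D, whose 0.0759 /min is less than the 0.158 /min of X yet about half of it, so [D]* is a rough figure. This gave me the ratio I carried:

F = 2.5 /M/min × 66.0 mM / (2.3 /M/min × [D]*) = 12.5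

F is the fate ratio, a selectivity factor: the rate of G into G.X over the rate of G into G.D, with [X] as charged and [D] at its plateau. On that ratio I gave the part F/(1 + F) = 92.6% of the G spent to G.X.

The G + X step by itself takes [X] down towards 33.0 mM. Treating that step alone as second order, I got at 25 min:

[G]/[X] = (33 mM/66.0 mM) × exp(−2.5 /M/min × 33.0 mM × 25 min) = 0.0636

That leaves 6.79% of the G charged, so I expected the curve of G.X in winter to reach 86.3%. My reckoning stopped there and gave me no figure for the other flasks.

The forecast put winter first at 84%, below my figure, with spring at 76%, noon at 70%, dawn at 65.5% and midnight at 65%, holding that “all the X is there at once, while D is still building up from the solid”.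

The simulation put winter first, with G.X at 86.6% there, 75.4% in spring, 74.3% in noon, 65.4% in dawn and 65.0% in midnight; winter had 6.5% of its G left.

Winter ended at 86.6% G.X against 6.96% G.D, a ratio of 12.4 summed over the run, beside F of 12.5; [D] at the end stood at 7.96 mM and [X] at 25.6 mM, neither being the value I had reckoned with, but the G + X step had 87% of its turnover behind it at 12.5 min. For a neighbouring flask like winter but with 16 mM of X, the same formula gives F = 1.68, and that flask ended at 33.3% G.X against 22.1% G.D, with 44.6% of its G unreacted.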